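**Retrosynthetic overview**
1. Target 22 ⇐ two-electron dehydrogenation of the leuco lactone 21 ⇐ global O-demethylation of the tetramethyl ether 20.
2. Furan C–O bond of 20 ⇐ intramolecular Ullmann etherification of the bromo-phenol lactone 19.
3. Key C–C bond (dibenzofuran C1 to the aryl-acetic carbon) ⇐ TiCl4-mediated Mukaiyama–Michael addition of silyl ketene acetal 17 to aryl-quinone 14, then lactonisation.
4. Quinone 14 ⇐ oxidation of phenol 13 ⇐ Suzuki coupling of boronate 10 with dibromide 11 ⇐ directed ortho-metalation of MOM ether 8 ⇐ phenol 7 ⇐ 2,6-dimethoxybiphenyl 3 (Suzuki of 1 and 2).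
5. Ring order: terphenyl-type carbon frame → quinone → butanolide ring → furan ring → quinone methide.

Assumption: the target has no stereocentre and no stereogenic double bond, so there is no enantiomer to control; C-3 of the lactone in 18–21 is formed racemic and becomes sp2 in the last step.

**Step 1**
Reactants: 1 2-bromo-1,3-dimethoxybenzene; 2 phenylboronic acid
Product: 3 2,6-dimethoxybiphenyl
Conditions: Pd(OAc)2 (2 mol %), SPhos (4 mol %), K3PO4, toluene/H2O, 100 °C
Reagents that add atoms: none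
Why: Suzuki–Miyaura coupling; SPhos handles the di-ortho-substituted, electron-rich bromide.

**Step 2**
Reactants: 3 2,6-dimethoxybiphenyl
Product: 4 3-bromo-2,6-dimethoxybiphenyl
Conditions: NBS (1.0 equiv), MeCN, 0 °C → rt
Reagents that add atoms: N-bromosuccinimide, O=C1CCC(=O)N1Br
Why: Electrophilic aromatic bromination goes ortho to one OMe and para to the other, the only doubly activated position (C3 and C5 are equivalent), so one mono-bromide forms.

**Step 3**
Reactants: 4 3-bromo-2,6-dimethoxybiphenyl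
Product: 7 2,4-dimethoxy-3-phenylphenol, via aryllithium 5 (not isolated), via dimethyl arylboronate 6 (not isolated)
Conditions: n-BuLi, THF, −78 °C; B(OMe)3, −78 °C → rt; 30 % H2O2, aq. NaOH, 0 °C → rt; acid work-up
Reagents that add atoms: hydrogen peroxide, OO
Why: Lithium–bromine exchange, borylation and oxidative 1,2-aryl shift from boron to oxygen replace Br by OH at a defined position.

**Step 4**
Reactants: 7 2,4-dimethoxy-3-phenylphenol
Product: 8 1-(methoxymethoxy)-2,4-dimethoxy-3-phenylbenzene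
Conditions: MOMCl, iPr2NEt, CH2Cl2, 0 °C → rt
Reagents that add atoms: chloromethyl methyl ether, COCCl
Why: O-Alkylation of the phenol (MOM protection) installs a strong ortho-directing group that stays distinct from the two methyl ethers.

**Step 5**
Reactants: 8 1-(methoxymethoxy)-2,4-dimethoxy-3-phenylbenzene
Product: 10 2-[3,5-dimethoxy-2-(methoxymethoxy)-4-phenylphenyl]-4,4,5,5-tetramethyl-1,3,2-dioxaborolane, via ortho-lithiated ether 9 (not isolated)
Conditions: n-BuLi, TMEDA, THF, −78 → 0 °C; iPrOBpin, −78 °C → rt; aqueous work-up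
Reagents that add atoms: 2-isopropoxy-4,4,5,5-tetramethyl-1,3,2-dioxaborolane, CC(C)OB1OC(C)(C)C(C)(C)O1
Why: Directed ortho-metalation; OMOM outranks OMe as director and its only free ortho position is C6, so boron enters next to the future furan oxygen.

**Step 6**
Reactants: 10 the pinacol boronate; 11 1,2-dibromo-4,5-dimethoxybenzene (3 equiv)
Product: 12 2'-bromo-3,4',5,5'-tetramethoxy-2-(methoxymethoxy)-4-phenyl-1,1'-biphenyl
Conditions: Pd(PPh3)4 (5 mol %), K2CO3, DME/H2O, 85 °C
Reagents that add atoms: none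
Why: Suzuki–Miyaura coupling; the symmetric dibromide is in excess and the remaining C–Br of the product is more hindered, so mono-coupling dominates.

**Step 7**
Reactants: 12 the MOM-protected bromobiaryl
Product: 13 6-(2-bromo-4,5-dimethoxyphenyl)-2,4-dimethoxy-3-phenylphenol
Conditions: conc. HCl (cat.), MeOH, 50 °C
Reagents that add atoms: none
Why: Acid-catalysed acetal exchange removes the MOM group while aryl methyl ethers and the aryl bromide are inert.

**Step 8**
Reactants: 13 6-(2-bromo-4,5-dimethoxyphenyl)-2,4-dimethoxy-3-phenylphenol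
Product: 14 2-(2-bromo-4,5-dimethoxyphenyl)-6-methoxy-5-phenyl-1,4-benzoquinone
Conditions: PhI(OAc)2 (1.1 equiv), MeCN/H2O 2:1, 0 °C → rt
Reagents that add atoms: water, O
Why: Hypervalent-iodine oxidative demethylation of a p-methoxyphenol; water adds para at the OMe-bearing carbon and methanol is lost, while the OH-free bromoveratrole ring is untouched.

**Step 9**
Reactants: 15 methyl 2-(4-methoxyphenyl)acetate
Product: 17 1-methoxy-2-(4-methoxyphenyl)-1-(trimethylsilyloxy)ethene (E/Z mixture), via lithium ester enolate 16 (not isolated)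
Conditions: LDA (1.1 equiv), THF, −78 °C; TMSCl, −78 °C → rt; pentane, filter, concentrate
Reagents that add atoms: chlorotrimethylsilane, C[Si](C)(C)Cl
Why: Kinetic ester enolisation and O-silylation give the silyl ketene acetal; its alkene geometry is irrelevant.

**Step 10 (key step)**
Reactants: 14 the aryl-quinone; 17 the silyl ketene acetal (1.5 equiv)
Product: 19 4-(2-bromo-4,5-dimethoxyphenyl)-5-hydroxy-6-methoxy-3-(4-methoxyphenyl)-7-phenyl-1-benzofuran-2(3H)-one (racemic), via hydroquinone ester 18 (not isolated)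
Conditions: TiCl4 (1.1 equiv), CH2Cl2, −78 °C; aq. NaHCO3; crude, TsOH·H2O (10 mol %), toluene, 80 °C
Reagents that add atoms: none
Why: Intermolecular Mukaiyama–Michael addition: TiCl4 chelated by the C1 carbonyl and the adjacent OMe activates the only unsubstituted ring carbon (β to that carbonyl); the adduct aromatises and the OH ortho to the new side chain closes the lactone; the new C-3 centre is racemic and is erased in step 13.

**Step 11**
Reactants: 19 the bromo-phenol lactone
Product: 20 2-(2-hydroxy-4,7,8-trimethoxy-3-phenyldibenzo[b,d]furan-1-yl)-2-(4-methoxyphenyl)acetic acid 2-O-lactone (racemic)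
Conditions: CuI (10 mol %), 1,10-phenanthroline (20 mol %), Cs2CO3 (2.5 equiv), degassed NMP, 100 °C, Ar; 1 M HCl work-up
Reagents that add atoms: none
Why: Intramolecular Ullmann-type C–O coupling of the only free phenol with the ortho-bromide across the biaryl bond closes the furan; the lactone is carried as its enolate under strict exclusion of O2 and reprotonated on work-up.

**Step 12**
Reactants: 20 the tetramethyl ether
Product: 21 2-(2,4,7,8-tetrahydroxy-3-phenyldibenzo[b,d]furan-1-yl)-2-(4-hydroxyphenyl)acetic acid 2-O-lactone (racemic leuco form)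
Conditions: BBr3 (8 equiv), CH2Cl2, −78 °C → rt, Ar; H2O quench
Reagents that add atoms: none
Why: Lewis-acid O-demethylation cleaves all four aryl methyl ethers; the aryl lactone and the dibenzofuran survive.

**Step 13**
Reactants: 21 the leuco lactone
Product: 22 target CNP0139113.0 (p-quinone methide lactone)
Conditions: p-chloranil (1.05 equiv), degassed 1,4-dioxane, rt → 50 °C, Ar
Reagents that add atoms: none
Why: Dehydrogenation of the electron-rich p-hydroxybenzylic lactone to the extended p-quinone methide; chloranil is too weak an oxidant to take the catechol on to an o-quinone.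

**Compound list**
1 | 2-bromo-1,3-dimethoxybenzene | COc1cccc(OC)c1Br | starting material
2 | phenylboronic acid | OB(O)c1ccccc1 | starting material
3 | 2,6-dimethoxybiphenyl | COc1cccc(OC)c1-c1ccccc1 | intermediate
4 | 3-bromo-2,6-dimethoxybiphenyl | COc1ccc(Br)c(OC)c1-c1ccccc1 | intermediate
5 | (2,4-dimethoxy-3-phenylphenyl)lithium | COc1ccc([Li])c(OC)c1-c1ccccc1 | intermediate (not isolated)
6 | dimethyl (2,4-dimethoxy-3-phenylphenyl)boronate | COc1ccc(B(OC)OC)c(OC)c1-c1ccccc1 | intermediate (not isolated)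
7 | 2,4-dimethoxy-3-phenylphenol | COc1ccc(O)c(OC)c1-c1ccccc1 | intermediate
8 | 1-(methoxymethoxy)-2,4-dimethoxy-3-phenylbenzene | COCOc1ccc(OC)c(-c2ccccc2)c1OC | intermediate
9 | [3,5-dimethoxy-2-(methoxymethoxy)-4-phenylphenyl]lithium | COCOc1c([Li])cc(OC)c(-c2ccccc2)c1OC | intermediate (not isolated)
10 | 2-[3,5-dimethoxy-2-(methoxymethoxy)-4-phenylphenyl]-4,4,5,5-tetramethyl-1,3,2-dioxaborolane | COCOc1c(B2OC(C)(C)C(C)(C)O2)cc(OC)c(-c2ccccc2)c1OC | intermediate
11 | 1,2-dibromo-4,5-dimethoxybenzene | COc1cc(Br)c(Br)cc1OC | starting material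
12 | 2'-bromo-3,4',5,5'-tetramethoxy-2-(methoxymethoxy)-4-phenyl-1,1'-biphenyl | COCOc1c(-c2cc(OC)c(OC)cc2Br)cc(OC)c(-c2ccccc2)c1OC | intermediate
13 | 6-(2-bromo-4,5-dimethoxyphenyl)-2,4-dimethoxy-3-phenylphenol | Oc1c(-c2cc(OC)c(OC)cc2Br)cc(OC)c(-c2ccccc2)c1OC | intermediate
14 | 2-(2-bromo-4,5-dimethoxyphenyl)-6-methoxy-5-phenyl-1,4-benzoquinone | COC1=C(c2ccccc2)C(=O)C=C(c2cc(OC)c(OC)cc2Br)C1=O | intermediate
15 | methyl 2-(4-methoxyphenyl)acetate | COC(=O)Cc1ccc(OC)cc1 | starting material
16 | lithium enolate of methyl 2-(4-methoxyphenyl)acetate | COC(O[Li])=Cc1ccc(OC)cc1 | intermediate (not isolated)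
17 | 1-methoxy-2-(4-methoxyphenyl)-1-(trimethylsilyloxy)ethene (E/Z mixture) | COC(O[Si](C)(C)C)=Cc1ccc(OC)cc1 | intermediate
18 | methyl 2-[2-(2-bromo-4,5-dimethoxyphenyl)-3,6-dihydroxy-4-methoxy-5-phenylphenyl]-2-(4-methoxyphenyl)acetate (racemic) | COC(=O)C(c1ccc(OC)cc1)c1c(O)c(-c2ccccc2)c(OC)c(O)c1-c1cc(OC)c(OC)cc1Br | intermediate (not isolated)
19 | 4-(2-bromo-4,5-dimethoxyphenyl)-5-hydroxy-6-methoxy-3-(4-methoxyphenyl)-7-phenyl-1-benzofuran-2(3H)-one (racemic) | O=C1Oc2c(-c3ccccc3)c(OC)c(O)c(-c3cc(OC)c(OC)cc3Br)c2C1c1ccc(OC)cc1 | intermediate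
20 | 2-(2-hydroxy-4,7,8-trimethoxy-3-phenyldibenzo[b,d]furan-1-yl)-2-(4-methoxyphenyl)acetic acid 2-O-lactone (racemic) | O=C1Oc2c(-c3ccccc3)c(OC)c3oc4cc(OC)c(OC)cc4c3c2C1c1ccc(OC)cc1 | intermediate
21 | 2-(2,4,7,8-tetrahydroxy-3-phenyldibenzo[b,d]furan-1-yl)-2-(4-hydroxyphenyl)acetic acid 2-O-lactone (racemic) | O=C1Oc2c(-c3ccccc3)c(O)c3oc4cc(O)c(O)cc4c3c2C1c1ccc(O)cc1 | intermediate
22 | CNP0139113.0 (achiral quinone methide lactone) | O=C1OC2=C(c3ccccc3)C(=O)c3oc4cc(O)c(O)cc4c3C2=C1c1ccc(O)cc1 | target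

**Totals**
Total step count: 13. Longest linear sequence: 12 steps (steps 1–8 and 10–13; step 9 is a one-step branch).

**Three steps most likely to fail**

Step 10 (key Michael addition). The quinone is hindered next to the reacting carbon, and electron transfer, O-attack or displacement of the ring OMe could compete. The fallback sets out from quinone 14 and uses a soft, non-reducing stabilised donor instead of the silyl ketene acetal. Commercial diethyl 2-(4-methoxyphenyl)malonate with catalytic DBU in CH2Cl2 at 0 °C (quinone added slowly) gives, by base-catalysed Michael addition, diethyl 2-[2-(2-bromo-4,5-dimethoxyphenyl)-3,6-dihydroxy-4-methoxy-5-phenylphenyl]-2-(4-methoxyphenyl)malonate F1. This lactonises in the flask to ethyl 4-(2-bromo-4,5-dimethoxyphenyl)-5-hydroxy-6-methoxy-3-(4-methoxyphenyl)-2-oxo-7-phenyl-3H-1-benzofuran-3-carboxylate F2. Heating F2 in AcOH/6 M HCl at 100 °C hydrolyses and decarboxylates the malonate-type ester and returns to the route at lactone 19.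

Step 11 (Ullmann closure). The 3-aryl lactone is C–H acidic, and its enolate may be arylated, autoxidised or may poison copper. The fallback sets out from 19 and replaces metal-catalysed C–O coupling under carbonate base by acid-catalysed cyclodehydration of a 2,2'-biphenol. Miyaura borylation (B2pin2, Pd(dppf)Cl2, KOAc, dioxane, 90 °C) gives 5-hydroxy-6-methoxy-4-[4,5-dimethoxy-2-(4,4,5,5-tetramethyl-1,3,2-dioxaborolan-2-yl)phenyl]-3-(4-methoxyphenyl)-7-phenyl-1-benzofuran-2(3H)-one F3. Oxidation with NaBO3·4H2O in THF/H2O at rt gives 5-hydroxy-4-(2-hydroxy-4,5-dimethoxyphenyl)-6-methoxy-3-(4-methoxyphenyl)-7-phenyl-1-benzofuran-2(3H)-one F4. TsOH in refluxing toluene (Dean–Stark) then closes the furan by ipso-substitution at the phenol carbon that is activated by its para- and meta-methoxy groups, returning to the route at 20.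

Step 13 (final oxidation). The substrate and product carry a free catechol and phenol, so over-oxidation or oligomerisation is possible. The fallback sets out from 20 and fixes the oxidation level before the phenols are unveiled. LiHMDS in THF at −78 °C followed by NBS gives 2-bromo-2-(2-hydroxy-4,7,8-trimethoxy-3-phenyldibenzo[b,d]furan-1-yl)-2-(4-methoxyphenyl)acetic acid 2-O-lactone F5. BBr3 in CH2Cl2 (−78 °C → rt) then ionises the tertiary benzylic bromide; the resulting O-methyl quinone-methide oxocarbenium is demethylated by bromide, and the other three methyl ethers are cleaved normally. This gives 22 directly with no oxidant in the presence of the catechol, bypassing 21.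

**Further compounds**
F1 | step 10 | diethyl 2-[2-(2-bromo-4,5-dimethoxyphenyl)-3,6-dihydroxy-4-methoxy-5-phenylphenyl]-2-(4-methoxyphenyl)malonate | CCOC(=O)C(C(=O)OCC)(c1ccc(OC)cc1)c1c(O)c(-c2ccccc2)c(OC)c(O)c1-c1cc(OC)c(OC)cc1Br
F2 | step 10 | ethyl 4-(2-bromo-4,5-dimethoxyphenyl)-5-hydroxy-6-methoxy-3-(4-methoxyphenyl)-2-oxo-7-phenyl-3H-1-benzofuran-3-carboxylate (racemic) | CCOC(=O)C1(c2ccc(OC)cc2)C(=O)Oc2c(-c3ccccc3)c(OC)c(O)c(-c3cc(OC)c(OC)cc3Br)c21
F3 | step 11 | 5-hydroxy-6-methoxy-4-[4,5-dimethoxy-2-(4,4,5,5-tetramethyl-1,3,2-dioxaborolan-2-yl)phenyl]-3-(4-methoxyphenyl)-7-phenyl-1-benzofuran-2(3H)-one (racemic) | O=C1Oc2c(-c3ccccc3)c(OC)c(O)c(-c3cc(OC)c(OC)cc3B3OC(C)(C)C(C)(C)O3)c2C1c1ccc(OC)cc1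
F4 | step 11 | 5-hydroxy-4-(2-hydroxy-4,5-dimethoxyphenyl)-6-methoxy-3-(4-methoxyphenyl)-7-phenyl-1-benzofuran-2(3H)-one (racemic) | O=C1Oc2c(-c3ccccc3)c(OC)c(O)c(-c3cc(OC)c(OC)cc3O)c2C1c1ccc(OC)cc1
F5 | step 13 | 2-bromo-2-(2-hydroxy-4,7,8-trimethoxy-3-phenyldibenzo[b,d]furan-1-yl)-2-(4-methoxyphenyl)acetic acid 2-O-lactone (racemic) | O=C1Oc2c(-c3ccccc3)c(OC)c3oc4cc(OC)c(OC)cc4c3c2C1(Br)c1ccc(OC)cc1
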